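The C4–C9 stretch of the target (CH2, CHOH, trans-oxirane C6–O–C7, CHOH, CH2) is twofold-symmetric about its oxirane and carries the threo,trans,threo array 5S,6R,7R,8S of L-iditol. The plan therefore rests on cutting C9–C10 and C3–C4 back to 1,2:3,4:5,6-trianhydro-L-iditol, built from D-mannitol. In the key step the copper-catalysed Grignard reagent of the PMB-protected C10–C22 bromide opens one of the two homotopic terminal oxiranes of this C2-symmetric triepoxide at CH2; one operation forms C9–C10 and installs the finished C5–C8 stereoarray, central oxirane included. Lithiated ethyl propiolate then opens the twin oxirane, and ynoate macrolactonisation, desilylation and Lindlar reduction complete the route.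

Key step: step 11

Remark: locants C1–C22 are those of the target (C1 lactone carbonyl, C21 methyl carbinol); compounds 1–11 keep carbohydrate numbering; the CIP labels at C6 and C7 change on O-silylation although the geometry does not.

Step 1
Reactants: 1 1,2:5,6-di-O-isopropylidene-D-mannitol
Product: 3 diacetonide mannitol 3,4-cyclic sulfate, via cyclic sulfite 2 (not isolated)
Conditions: SOCl2, Et3N, CH2Cl2, 0 °C; then RuCl3·xH2O (cat.), NaIO4, MeCN/H2O, 0 °C to rt
Reagents that add atoms: thionyl chloride, O=S(Cl)Cl; sodium periodate, [Na+].[O-]I(=O)(=O)=O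
Why: The free threo 3,4-diol is closed to its cyclic sulfite and oxidised at sulfur by catalytic RuO4 (cyclic sulfate synthesis), which touches no stereocentre and leaves both dioxolanes intact.

Step 2
Reactants: 3 diacetonide mannitol 3,4-cyclic sulfate
Product: 5 3-bromo-3-deoxy-1,2:5,6-di-O-isopropylidene-D-altritol, via lithium bromo sulfate 4 (not isolated)
Conditions: LiBr, THF, reflux; then H2SO4 (cat.), H2O (1.5 equiv), THF, rt
Reagents that add atoms: lithium bromide, [Li+].[Br-]
Why: Bromide opens the cyclic sulfate by SN2 with inversion at one of its two homotopic carbons, and the alkyl sulfate monoester is then hydrolysed at the S–O bond by catalytic acid with near-stoichiometric water, conditions that spare isopropylidene acetals.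

Step 3
Reactants: 5 3-bromo-3-deoxy-1,2:5,6-di-O-isopropylidene-D-altritol
Product: 6 3,4-anhydro-1,2:5,6-di-O-isopropylidene-D-mannitol
Conditions: K2CO3, MeOH, 0 °C to rt
Reagents that add atoms: none
Why: Intramolecular Williamson etherification in which the C4 alkoxide displaces bromide from the back, so the bromine-bearing carbon is inverted a second time and the trans-oxirane keeps the D-manno configuration at both carbons.

Step 4
Reactants: 6 3,4-anhydro-1,2:5,6-di-O-isopropylidene-D-mannitol
Product: 7 3,4-anhydro-D-mannitol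
Conditions: AcOH/H2O 4:1, rt to 40 °C; evaporation with toluene
Reagents that add atoms: none
Why: Acid-catalysed acetal hydrolysis removes the two terminal dioxolanes, while the 2,3-disubstituted oxirane, flanked on both sides by electron-withdrawing C–O bonds, should resist acid opening as 2,3-anhydro sugars do under the same conditions.

Step 5
Reactants: 7 3,4-anhydro-D-mannitol
Product: 9 3,4-anhydro-1,6-di-O-benzoyl-2,5-di-O-methanesulfonyl-D-mannitol, via 1,6-dibenzoate 8 (not isolated)
Conditions: BzCl (2.05 equiv), pyridine/CH2Cl2, −40 °C; then MsCl (3 equiv), 0 °C to rt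
Reagents that add atoms: benzoyl chloride, O=C(Cl)c1ccccc1; methanesulfonyl chloride, CS(=O)(=O)Cl
Why: Low-temperature benzoylation is selective for the two primary hydroxyls of the C2-symmetric tetraol, and the remaining secondary hydroxyls are then mesylated in the same pyridine solution (selective O-acylation, then sulfonylation).

Step 6
Reactants: 9 3,4-anhydro-1,6-di-O-benzoyl-2,5-di-O-methanesulfonyl-D-mannitol
Product: 11 1,2:3,4:5,6-trianhydro-L-iditol, via dimesyl diol 10 (not isolated)
Conditions: K2CO3, MeOH/CH2Cl2, 0 °C to rt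
Reagents that add atoms: none
Why: Methanolysis of the benzoates (transesterification) frees the primary alkoxides, each of which displaces the adjacent secondary mesylate in a 3-exo-tet Williamson closure with inversion at C2 and C5, turning D-manno into L-ido while the central oxirane is untouched.

Step 7
Reactants: 12 10-bromodec-1-ene; 13 (R)-propylene oxide
Product: 15 (R)-tridec-12-en-2-ol, via dec-9-enylmagnesium bromide 14 (not isolated)
Conditions: Mg, THF; then 13, CuI (10 mol%), THF, −30 to 0 °C; aq. NH4Cl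
Reagents that add atoms: none
Why: Copper-catalysed Grignard opening of a terminal epoxide occurs at the CH2 carbon, so the purchased (R) carbinol centre is not involved and is carried unchanged.

Step 8
Reactants: 15 (R)-tridec-12-en-2-ol
Product: 16 (R)-12-(4-methoxybenzyloxy)tridec-1-ene
Conditions: NaH, PMBCl, Bu4NI (cat.), THF/DMF, 0 °C to rt
Reagents that add atoms: 4-methoxybenzyl chloride, COc1ccc(CCl)cc1
Why: Williamson etherification of the secondary alkoxide installs an ether that tolerates the organomagnesium, Lewis-acid and silylation steps and is later removed oxidatively.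

Step 9
Reactants: 16 (R)-12-(4-methoxybenzyloxy)tridec-1-ene
Product: 18 (R)-12-(4-methoxybenzyloxy)tridecan-1-ol, via B-alkyl-9-BBN 17 (not isolated)
Conditions: 9-BBN, THF, 0 °C to rt; then NaOH, H2O2, 0 °C to rt
Reagents that add atoms: hydrogen peroxide, OO
Why: Hydroboration with bulky 9-BBN places boron on the terminal carbon (anti-Markovnikov), and alkaline peroxide converts the C–B bond into the primary alcohol (hydroboration–oxidation).

Step 10
Reactants: 18 (R)-12-(4-methoxybenzyloxy)tridecan-1-ol
Product: 19 (R)-13-bromo-2-(4-methoxybenzyloxy)tridecane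
Conditions: CBr4, PPh3, CH2Cl2, 0 °C
Reagents that add atoms: carbon tetrabromide, BrC(Br)(Br)Br
Why: The Appel reaction converts the primary alcohol into the bromide under near-neutral conditions that leave the PMB ether and the remote stereocentre untouched.

Step 11
Reactants: 19 (R)-13-bromo-2-(4-methoxybenzyloxy)tridecane; 11 1,2:3,4:5,6-trianhydro-L-iditol
Product: 21 C4–C22 diepoxy alcohol (terminal 4,5-oxirane; trans-6,7-oxirane; 8-OH; 21-OPMB; 5S,6R,7R,8S,21R), via Grignard reagent 20 (not isolated)
Conditions: Mg, BrCH2CH2Br (cat.), THF, 45 °C; then added slowly to 11 (3 equiv), CuI (10 mol%), THF, −40 to −20 °C; aq. NH4Cl at −40 °C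
Reagents that add atoms: none
Why: Transmetalation of 20 to a monovalent-copper alkyl species is followed by delivery of the alkyl group to the unsubstituted CH2 of one monosubstituted oxirane with backside C–O cleavage; relief of three-ring strain makes C9–C10 bond formation irreversible and leaves a magnesium alkoxide at C8. The closest known reaction type is the copper-catalysed Grignard opening of C2-symmetric bis-terminal polyepoxides (1,2:5,6-dianhydrohexitols, 1,2:3,4-diepoxybutane) at their CH2 termini. No ring is closed and no stereocentre is created: C5–C8 arrive fully configured in 11, and because attack is at CH2 the carbinol carbon C8 is not at risk. The two terminal oxiranes are homotopic, so either gives the same compound and only mono- versus bis-opening needs control, which slow addition of 20 to a threefold excess of recoverable 11 should secure. Site selectivity over the central oxirane rests on both of its carbons being secondary, screened by the flanking rings and electronically retarded toward SN2 by the adjacent C–O bonds. Cold quenching of the magnesium alkoxide in THF should keep Payne-type epoxide migration from competing.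

Step 12
Reactants: 21 C4–C22 diepoxy alcohol
Product: 22 8-O-TBS ether of the C4–C22 diepoxide (5S,6R,7S,8S,21R)
Conditions: TBSOTf, 2,6-lutidine, CH2Cl2, −78 °C
Reagents that add atoms: tert-butyldimethylsilyl triflate, CC(C)(C)[Si](C)(C)OS(=O)(=O)C(F)(F)F
Why: Silylation with a silyl triflate and a hindered pyridine base proceeds at −78 °C without forming an alkoxide, so the acidic proton is removed before the Lewis-acid alkynylation and epoxide migration cannot start.

Step 13
Reactants: 22 8-O-TBS diepoxide; 23 ethyl propiolate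
Product: 25 ethyl (5S,6R,7S,8S,21R)-8-(tert-butyldimethylsilyloxy)-6,7-epoxy-5-hydroxy-21-(4-methoxybenzyloxy)docos-2-ynoate, via lithium acetylide 24 (not isolated)
Conditions: 23 (2 equiv), n-BuLi, THF, −78 °C; BF3·OEt2 (2 equiv), −78 °C; then 22, −78 °C; aq. NH4Cl at −78 °C
Reagents that add atoms: none
Why: Yamaguchi–Hirao alkynylation: the BF3-activated terminal oxirane is opened at its CH2 by the lithium acetylide to form C3–C4, C5 keeps its configuration because it is not the site of attack, and the hindered, inductively deactivated central oxirane should not compete at −78 °C.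

Step 14
Reactants: 25 C1–C22 hydroxy ynoate
Product: 26 ethyl (5S,6S,7S,8S,21R)-5,8-bis(tert-butyldimethylsilyloxy)-6,7-epoxy-21-(4-methoxybenzyloxy)docos-2-ynoate
Conditions: TBSOTf, 2,6-lutidine, CH2Cl2, −78 to 0 °C
Reagents that add atoms: tert-butyldimethylsilyl triflate, CC(C)(C)[Si](C)(C)OS(=O)(=O)C(F)(F)F
Why: The same base-buffered silyl triflate protection caps the C5 carbinol, so that only the C21 hydroxyl will be free at the lactonisation stage.

Step 15
Reactants: 26 bis-TBS PMB ynoate
Product: 27 ethyl (5S,6S,7S,8S,21R)-5,8-bis(tert-butyldimethylsilyloxy)-6,7-epoxy-21-hydroxydocos-2-ynoate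
Conditions: DDQ, CH2Cl2/pH 7 phosphate buffer 10:1, 0 °C to rt
Reagents that add atoms: none
Why: Oxidative PMB cleavage by DDQ (hydride abstraction from the electron-rich benzylic position, then hydrolysis) is selective for the PMB ether, and the buffer protects the silyl ethers and the oxirane.

Step 16
Reactants: 27 bis-TBS hydroxy ynoate
Product: 28 (5S,6S,7S,8S,21R)-5,8-bis(tert-butyldimethylsilyloxy)-6,7-epoxy-21-hydroxydocos-2-ynoic acid
Conditions: LiOH·H2O (3 equiv), THF/H2O 3:1, 0 °C; then cold 0.5 M HCl to pH 3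
Reagents that add atoms: lithium hydroxide, [Li+].[OH-]
Why: Saponification of the electron-poor ynoate ester is fast at 0 °C and gives a carboxylate that no longer undergoes conjugate addition or alkyne–allene isomerisation, while the TBS ethers and the oxirane are inert to cold aqueous LiOH.

Step 17
Reactants: 28 bis-TBS ynoic seco acid
Product: 30 (5S,6S,7S,8S,21R)-5,8-bis(tert-butyldimethylsilyloxy)-6,7-epoxydocos-2-yn-21-olide (22-membered lactone), via mixed anhydride 29 (not isolated)
Conditions: 2,4,6-Cl3C6H2COCl, Et3N, THF, rt; then syringe-pump addition to DMAP, toluene, rt (final 1 mM)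
Reagents that add atoms: none
Why: Yamaguchi macrolactonisation: the only free hydroxyl (C21) attacks the DMAP-activated acyl group at high dilution, closing the ring at the acyl C1–O bond with retention at C21, and the ynoate avoids the Z to E isomerisation that an activated Z-enoate would risk.

Step 18
Reactants: 30 bis-TBS ynoate macrolactone
Product: 31 (5S,6R,7R,8S,21R)-6,7-epoxy-5,8-dihydroxydocos-2-yn-21-olide
Conditions: HF·pyridine, pyridine, THF, 0 °C to rt
Reagents that add atoms: none
Why: Buffered HF desilylation generates no alkoxide, so Payne migration is avoided, the deactivated oxirane should tolerate it as in other late-stage epoxide-bearing macrolides, and the linear alkyne prevents the freed C5 hydroxyl from translactonising to a six-membered ring.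

Step 19
Reactants: 31 ynoate macrolactone diol
Product: 32 CIML C
Conditions: H2 (1 atm), Lindlar catalyst (Pd/CaCO3 poisoned with Pb(OAc)2), quinoline, EtOAc, rt
Reagents that add atoms: none
Why: Lindlar semi-hydrogenation adds hydrogen syn to the ring alkyne to give the Z-enoate, and the neutral conditions leave the oxirane untouched and should not trigger translactonisation of the 5-hydroxy Z-enoate.

Compound list
1 | 1,2:5,6-di-O-isopropylidene-D-mannitol | CC1(C)OC[C@@H](O1)[C@@H](O)[C@H](O)[C@H]2COC(C)(C)O2 | starting material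
2 | 1,2:5,6-di-O-isopropylidene-D-mannitol 3,4-cyclic sulfite | CC1(C)OC[C@@H](O1)[C@H]3OS(=O)O[C@@H]3[C@H]2COC(C)(C)O2 | intermediate
3 | 1,2:5,6-di-O-isopropylidene-D-mannitol 3,4-cyclic sulfate | CC1(C)OC[C@@H](O1)[C@H]3OS(=O)(=O)O[C@@H]3[C@H]2COC(C)(C)O2 | intermediate
4 | lithium 3-bromo-3-deoxy-1,2:5,6-di-O-isopropylidene-D-altritol 4-sulfate | CC1(C)OC[C@@H](O1)[C@H](Br)[C@H](OS(=O)(=O)[O-])[C@H]2COC(C)(C)O2.[Li+] | intermediate
5 | 3-bromo-3-deoxy-1,2:5,6-di-O-isopropylidene-D-altritol | CC1(C)OC[C@@H](O1)[C@H](Br)[C@H](O)[C@H]2COC(C)(C)O2 | intermediate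
6 | 3,4-anhydro-1,2:5,6-di-O-isopropylidene-D-mannitol (trans-oxirane) | CC1(C)OC[C@@H](O1)[C@H]2O[C@@H]2[C@H]3COC(C)(C)O3 | intermediate
7 | 3,4-anhydro-D-mannitol | OC[C@@H](O)[C@H]1O[C@@H]1[C@H](O)CO | intermediate
8 | 3,4-anhydro-1,6-di-O-benzoyl-D-mannitol | O=C(OC[C@@H](O)[C@H]1O[C@@H]1[C@H](O)COC(=O)c2ccccc2)c3ccccc3 | intermediate
9 | 3,4-anhydro-1,6-di-O-benzoyl-2,5-di-O-methanesulfonyl-D-mannitol | O=C(OC[C@@H](OS(C)(=O)=O)[C@H]1O[C@@H]1[C@H](OS(C)(=O)=O)COC(=O)c2ccccc2)c3ccccc3 | intermediate
10 | 3,4-anhydro-2,5-di-O-methanesulfonyl-D-mannitol | OC[C@@H](OS(C)(=O)=O)[C@H]1O[C@@H]1[C@H](OS(C)(=O)=O)CO | intermediate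
11 | 1,2:3,4:5,6-trianhydro-L-iditol, (2S,3R,4R,5S) | C1O[C@@H]1[C@H]2O[C@@H]2[C@@H]3CO3 | intermediate
12 | 10-bromodec-1-ene | C=CCCCCCCCCBr | starting material
13 | (R)-propylene oxide | C[C@@H]1CO1 | starting material
14 | dec-9-en-1-ylmagnesium bromide | C=CCCCCCCCC[Mg]Br | intermediate
15 | (R)-tridec-12-en-2-ol | C[C@@H](O)CCCCCCCCCC=C | intermediate
16 | (R)-12-(4-methoxybenzyloxy)tridec-1-ene | C[C@@H](OCc1ccc(OC)cc1)CCCCCCCCCC=C | intermediate
17 | B-[(R)-12-(4-methoxybenzyloxy)tridecyl]-9-borabicyclo[3.3.1]nonane | C[C@@H](OCc1ccc(OC)cc1)CCCCCCCCCCCB1C2CCCC1CCC2 | intermediate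
18 | (R)-12-(4-methoxybenzyloxy)tridecan-1-ol | C[C@@H](OCc1ccc(OC)cc1)CCCCCCCCCCCO | intermediate
19 | (R)-13-bromo-2-(4-methoxybenzyloxy)tridecane | C[C@@H](OCc1ccc(OC)cc1)CCCCCCCCCCCBr | intermediate
20 | [(R)-12-(4-methoxybenzyloxy)tridecyl]magnesium bromide | C[C@@H](OCc1ccc(OC)cc1)CCCCCCCCCCC[Mg]Br | intermediate
21 | C4–C22 diepoxy alcohol: terminal 4,5-oxirane, trans-6,7-oxirane, 8-OH, 21-OPMB (5S,6R,7R,8S,21R) | C[C@@H](OCc1ccc(OC)cc1)CCCCCCCCCCCC[C@H](O)[C@H]2O[C@@H]2[C@@H]3CO3 | intermediate
22 | 8-O-tert-butyldimethylsilyl ether of 21 (5S,6R,7S,8S,21R) | C[C@@H](OCc1ccc(OC)cc1)CCCCCCCCCCCC[C@H](O[Si](C)(C)C(C)(C)C)[C@H]2O[C@@H]2[C@@H]3CO3 | intermediate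
23 | ethyl propiolate | CCOC(=O)C#C | starting material
24 | ethyl 3-lithiopropiolate | CCOC(=O)C#C[Li] | intermediate
25 | ethyl (5S,6R,7S,8S,21R)-8-(tert-butyldimethylsilyloxy)-6,7-epoxy-5-hydroxy-21-(4-methoxybenzyloxy)docos-2-ynoate | C[C@@H](OCc1ccc(OC)cc1)CCCCCCCCCCCC[C@H](O[Si](C)(C)C(C)(C)C)[C@H]2O[C@@H]2[C@@H](O)CC#CC(=O)OCC | intermediate
26 | ethyl (5S,6S,7S,8S,21R)-5,8-bis(tert-butyldimethylsilyloxy)-6,7-epoxy-21-(4-methoxybenzyloxy)docos-2-ynoate | C[C@@H](OCc1ccc(OC)cc1)CCCCCCCCCCCC[C@H](O[Si](C)(C)C(C)(C)C)[C@H]2O[C@@H]2[C@@H](O[Si](C)(C)C(C)(C)C)CC#CC(=O)OCC | intermediate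
27 | ethyl (5S,6S,7S,8S,21R)-5,8-bis(tert-butyldimethylsilyloxy)-6,7-epoxy-21-hydroxydocos-2-ynoate | C[C@@H](O)CCCCCCCCCCCC[C@H](O[Si](C)(C)C(C)(C)C)[C@H]2O[C@@H]2[C@@H](O[Si](C)(C)C(C)(C)C)CC#CC(=O)OCC | intermediate
28 | (5S,6S,7S,8S,21R)-5,8-bis(tert-butyldimethylsilyloxy)-6,7-epoxy-21-hydroxydocos-2-ynoic acid | C[C@@H](O)CCCCCCCCCCCC[C@H](O[Si](C)(C)C(C)(C)C)[C@H]2O[C@@H]2[C@@H](O[Si](C)(C)C(C)(C)C)CC#CC(=O)O | intermediate
29 | mixed anhydride of 28 with 2,4,6-trichlorobenzoic acid | C[C@@H](O)CCCCCCCCCCCC[C@H](O[Si](C)(C)C(C)(C)C)[C@H]2O[C@@H]2[C@@H](O[Si](C)(C)C(C)(C)C)CC#CC(=O)OC(=O)c1c(Cl)cc(Cl)cc1Cl | intermediate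
30 | (5S,6S,7S,8S,21R)-5,8-bis(tert-butyldimethylsilyloxy)-6,7-epoxydocos-2-yn-21-olide | C[C@@H]1CCCCCCCCCCCC[C@H](O[Si](C)(C)C(C)(C)C)[C@H]2O[C@@H]2[C@@H](O[Si](C)(C)C(C)(C)C)CC#CC(=O)O1 | intermediate
31 | (5S,6R,7R,8S,21R)-6,7-epoxy-5,8-dihydroxydocos-2-yn-21-olide | C[C@@H]1CCCCCCCCCCCC[C@H](O)[C@H]2O[C@@H]2[C@@H](O)CC#CC(=O)O1 | intermediate
32 | CIML C, (2Z,5S,6R,7R,8S,21R)-6,7-epoxy-5,8-dihydroxydocos-2-en-21-olide | C[C@@H]1CCCCCCCCCCCC[C@H](O)[C@H]2O[C@@H]2[C@@H](O)C/C=C\C(=O)O1 | target

Total step count: 19 steps.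
Longest linear sequence: 15 steps (steps 1–6 and 11–19, from 1); the side-chain arm (steps 7–10) joins at step 11.

Steps most likely to fail

Step 11. The organocopper may open both terminal oxiranes of one molecule, magnesium bromide in the Grignard solution may open an oxirane to a bromohydrin, or the alkyl group may be delivered to the central oxirane. The fallback sets out from 16 and comes back at 21, and it replaces the sp3 organometallic by a halide-free acetylide at −78 °C. Lemieux–Johnson cleavage of the alkene of 16 (OsO4 cat., NaIO4, 2,6-lutidine, dioxane/H2O) would give (R)-11-(4-methoxybenzyloxy)dodecanal F1. The Ohira–Bestmann reagent (K2CO3, MeOH) would homologate it to (R)-12-(4-methoxybenzyloxy)tridec-1-yne F2. Its lithium acetylide with BF3·OEt2 in THF at −78 °C (Yamaguchi–Hirao alkynylation) would open one terminal oxirane of excess 11 at CH2 to the 10-ynyl diepoxy alcohol F3. Hydrogenation of the triple bond with H2 and RhCl(PPh3)3 in benzene/EtOH, which leaves oxiranes and the PMB ether alone, would return 21.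

Step 13. The ester-bearing lithium acetylide is thermally labile and may decompose or self-condense before it reaches the BF3-activated oxirane, leaving the epoxide unconsumed. The fallback sets out from 22 and comes back at 26, and it builds the ynoate in two stages. Lithium (trimethylsilyl)acetylide with BF3·OEt2 at −78 °C would open the terminal oxirane to the 5-hydroxy C-silyl alkyne F4. TBSOTf with 2,6-lutidine would give the bis-TBS C-silyl alkyne F5, and K2CO3 in MeOH would remove the alkynyl silane to give the bis-TBS terminal alkyne F6. Deprotonation with n-BuLi at −78 °C and acylation with ethyl chloroformate would deliver 26.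

Step 17. Acyl activation may be diverted by conjugate addition of DMAP or chloride to the activated ynoate, or by intermolecular esterification to oligomers. The fallback sets out from 27 and comes back at 30, and it activates the alcohol instead of the acid. Mitsunobu inversion of 27 with 4-nitrobenzoic acid (PPh3, DIAD, THF, 0 °C) would give the (21S)-4-nitrobenzoate F7. LiOH in THF/H2O would cleave both esters to the (21S)-hydroxy ynoic acid F8. Mitsunobu macrolactonisation (PPh3, DIAD, toluene, high dilution, 0 °C to rt) would form the O–C21 bond with a second inversion, restoring 21R in 30.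

Further compounds
F1 | step 11 | (R)-11-(4-methoxybenzyloxy)dodecanal | C[C@@H](OCc1ccc(OC)cc1)CCCCCCCCCC=O
F2 | step 11 | (R)-12-(4-methoxybenzyloxy)tridec-1-yne | C[C@@H](OCc1ccc(OC)cc1)CCCCCCCCCC#C
F3 | step 11 | C4–C22 diepoxy alcohol with a C10–C11 triple bond (5S,6R,7R,8S,21R) | C[C@@H](OCc1ccc(OC)cc1)CCCCCCCCCC#CC[C@H](O)[C@H]2O[C@@H]2[C@@H]3CO3
F4 | step 13 | C2–C22 8-O-TBS 5-hydroxy 6,7-epoxy 21-OPMB alkyne bearing SiMe3 at C2 (5S,6R,7S,8S,21R) | C[C@@H](OCc1ccc(OC)cc1)CCCCCCCCCCCC[C@H](O[Si](C)(C)C(C)(C)C)[C@H]2O[C@@H]2[C@@H](O)CC#C[Si](C)(C)C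
F5 | step 13 | 5,8-bis-O-TBS ether of F4 (5S,6S,7S,8S,21R) | C[C@@H](OCc1ccc(OC)cc1)CCCCCCCCCCCC[C@H](O[Si](C)(C)C(C)(C)C)[C@H]2O[C@@H]2[C@@H](O[Si](C)(C)C(C)(C)C)CC#C[Si](C)(C)C
F6 | step 13 | 5,8-bis-O-TBS 6,7-epoxy 21-OPMB C2–C22 terminal alkyne (5S,6S,7S,8S,21R) | C[C@@H](OCc1ccc(OC)cc1)CCCCCCCCCCCC[C@H](O[Si](C)(C)C(C)(C)C)[C@H]2O[C@@H]2[C@@H](O[Si](C)(C)C(C)(C)C)CC#C
F7 | step 17 | ethyl (5S,6S,7S,8S,21S)-5,8-bis(tert-butyldimethylsilyloxy)-6,7-epoxy-21-(4-nitrobenzoyloxy)docos-2-ynoate | C[C@H](OC(=O)c1ccc(cc1)[N+](=O)[O-])CCCCCCCCCCCC[C@H](O[Si](C)(C)C(C)(C)C)[C@H]2O[C@@H]2[C@@H](O[Si](C)(C)C(C)(C)C)CC#CC(=O)OCC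
F8 | step 17 | (5S,6S,7S,8S,21S)-5,8-bis(tert-butyldimethylsilyloxy)-6,7-epoxy-21-hydroxydocos-2-ynoic acid | C[C@H](O)CCCCCCCCCCCC[C@H](O[Si](C)(C)C(C)(C)C)[C@H]2O[C@@H]2[C@@H](O[Si](C)(C)C(C)(C)C)CC#CC(=O)O
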